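The dimethylpyran ring on ring B is closed at its aryl ether bond, O1''–C4', instead of the usual O–CMe2 bond. The feature exploited is that C3' is flanked by two oxygenated carbons, C2' (free OH) and C4' (pyran O), and carries a cis C=C. A coumarin lactone built on O2' (8-bromo-5-fluorocoumarin) is therefore used as a temporary ring: methyllithium opens it to the 2'-phenoxide and a Z-allylic tertiary alkoxide, which displaces fluoride at C4' in the same flask. Borylation and Suzuki coupling with a 3-iodochromone, made regiochemically unambiguously from a symmetrical phenol, then give the isoflavone.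

Key step: step 3

Assumption: 2,2-dimethyloxetane is taken as a purchasable reagent; the target has no stereocentre, so only the cis ring alkene and the substitution pattern need control.

Step 1
Reactants: 1 2-bromo-5-fluorophenol
Product: 2 3-bromo-6-fluoro-2-hydroxybenzaldehyde
Conditions: MgCl2, Et3N, (CH2O)n, MeCN, reflux
Reagents that add atoms: paraformaldehyde (as formaldehyde, C=O)
Why: Magnesium phenoxide-directed ortho-formylation (Casnati–Skattebøl reaction) delivers formaldehyde only ortho to the hydroxyl, so the single free ortho carbon (between OH and F) should be formylated, a second formaldehyde equivalent oxidising the benzylic alkoxide by hydride transfer.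

Step 2
Reactants: 2 3-bromo-6-fluoro-2-hydroxybenzaldehyde
Product: 4 8-bromo-5-fluoro-2H-chromen-2-one, via E-cinnamate ester 3 (not isolated)
Conditions: Ph3P=CHCO2Et, PhNEt2, reflux
Reagents that add atoms: ethyl (triphenylphosphoranylidene)acetate (CCOC(=O)C=P(c1ccccc1)(c1ccccc1)c1ccccc1)
Why: Wittig olefination with the stabilised ylide gives the E-cinnamate, which at this temperature should isomerise and lactonise onto the ortho phenol (one-pot Wittig–lactonisation coumarin synthesis), locking the C=C cis in a ring.

Step 3
Reactants: 4 8-bromo-5-fluoro-2H-chromen-2-one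
Product: 6 6-bromo-2,2-dimethyl-2H-chromen-5-ol, via dilithium Z-dianion 5 (not isolated)
Conditions: MeLi (2.2 equiv), THF, −78 to 0 °C; then DMPU, sealed tube, 90 °C; then H2O
Reagents that add atoms: methyllithium ([Li]C)
Why: Two equivalents of MeLi add to the lactone carbonyl (1,2-addition with ring opening to the Z-enone phenoxide, then 1,2-addition to the methyl ketone), so the cis C=C inherited from the coumarin holds the new tertiary lithium alkoxide beside the fluorine-bearing carbon (C5 of the coumarin, C4' of the target); on heating with DMPU the alkoxide adds to this carbon and fluoride leaves as LiF (addition–elimination SNAr), forming the O–C4' aryl ether bond. The closest known reaction types are the opening of coumarins to (Z)-2-(3-hydroxy-3-methylbut-1-enyl)phenols with methyllithium and the base-mediated intramolecular SNAr etherification of 2-fluoroaryl alkanols to chromans. The pyran ring closes by 6-exo-trig attack of oxygen on the aromatic carbon, while the lactone ring is opened in the same flask. No stereocentre is formed; the Z geometry required for closure is set by the lactone ring and is retained because the alkene is never deconjugated. The step needs the alkoxide to close on C4' rather than the phenoxide on the carbinol carbon (which would give the isomeric 5-fluorochromene), and C–F to react in preference to C–Br: under purely basic conditions the carbinol carbon cannot ionise, the fluorinated carbon is the only halogenated position ortho to the side chain, fluoride is the far better SNAr leaving group, and the para bromine activates it inductively. The quench is kept non-acidic so that any uncyclised diol does not close in the wrong sense.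

Step 4
Reactants: 6 6-bromo-2,2-dimethyl-2H-chromen-5-ol
Product: 8 2,2-dimethyl-6-(4,4,5,5-tetramethyl-1,3,2-dioxaborolan-2-yl)-2H-chromen-5-ol, via dilithiated chromenolate 7 (not isolated)
Conditions: n-BuLi (2.2 equiv), THF, −78 to −20 °C; then i-PrOBpin, −78 °C to rt; then H2O
Reagents that add atoms: 2-isopropoxy-4,4,5,5-tetramethyl-1,3,2-dioxaborolane (CC(C)OB1OC(C)(C)C(C)(C)O1)
Why: Deprotonation of the phenol followed by bromine–lithium exchange and trapping of the aryllithium with the isopropoxyboronate (lithiation–borylation) should convert C–Br into C–Bpin without a protecting group, the chromene C=C being inert to n-BuLi at low temperature.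

Step 5
Reactants: 9 resorcinol (benzene-1,3-diol)
Product: 10 1,3-bis(methoxymethoxy)benzene
Conditions: NaH, MOMCl, DMF, 0 °C to rt
Reagents that add atoms: chloromethyl methyl ether (COCCl)
Why: Williamson-type O-alkylation of the bis-phenoxide (acetal protection) installs two ortho-directing MOM ethers.

Step 6
Reactants: 10 1,3-bis(methoxymethoxy)benzene
Product: 12 4-[2,6-bis(methoxymethoxy)phenyl]-2-methylbutan-2-ol, via aryllithium 11 (not isolated)
Conditions: n-BuLi, THF, 0 °C to rt; then 2,2-dimethyloxetane, BF3·OEt2, −78 °C; then H2O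
Reagents that add atoms: 2,2-dimethyloxetane (CC1(C)CCO1)
Why: Directed ortho-metalation occurs at the carbon between the two MOM ethers, and the aryllithium should open the BF3-activated oxetane by SN2 attack at its unsubstituted CH2 (Lewis acid-promoted oxetane alkylation), giving the complete 3-hydroxy-3-methylbutyl chain in one operation.

Step 7
Reactants: 12 4-[2,6-bis(methoxymethoxy)phenyl]-2-methylbutan-2-ol
Product: 14 4-(3-hydroxy-3-methylbutyl)-3,5-bis(methoxymethoxy)phenol, via arylboronate 13 (not isolated)
Conditions: [Ir(OMe)(cod)]2 (1.5 mol %), dtbpy (3 mol %), B2pin2, THF, 80 °C; then H2O2, aq NaOH, 0 °C to rt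
Reagents that add atoms: bis(pinacolato)diboron (CC1(C)OB(OC1(C)C)B1OC(C)(C)C(C)(C)O1); hydrogen peroxide (OO)
Why: Sterically controlled iridium-catalysed C–H borylation takes the only C–H without an ortho substituent (para to the chain) to give boronate 13, and oxidation of its C–B bond with alkaline peroxide replaces the boron by the peroxide oxygen, giving a phenol that is symmetrical about the chain–OH axis.

Step 8
Reactants: 14 4-(3-hydroxy-3-methylbutyl)-3,5-bis(methoxymethoxy)phenol
Product: 15 4-(3-hydroxy-3-methylbutyl)-3,5-bis(methoxymethoxy)phenyl acetate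
Conditions: Ac2O, Et3N, CH2Cl2, 0 °C
Reagents that add atoms: acetic anhydride (CC(=O)OC(C)=O)
Why: Base-mediated O-acetylation is selective for the phenol, the hindered tertiary alcohol not being acylated without a nucleophilic catalyst.

Step 9
Reactants: 15 4-(3-hydroxy-3-methylbutyl)-3,5-bis(methoxymethoxy)phenyl acetate
Product: 16 1-[2-hydroxy-5-(3-hydroxy-3-methylbutyl)-4,6-bis(methoxymethoxy)phenyl]ethan-1-one
Conditions: hν (254 nm), degassed MeOH, rt
Reagents that add atoms: none
Why: Photo-Fries rearrangement (homolysis of the ester O–acyl bond and in-cage recombination) can deliver the acetyl group only to an ortho carbon because the para position carries the chain, and as the two ortho carbons are equivalent a single hydroxyacetophenone should result, with its free OH on the side remote from the chain.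

Step 10
Reactants: 16 1-[2-hydroxy-5-(3-hydroxy-3-methylbutyl)-4,6-bis(methoxymethoxy)phenyl]ethan-1-one
Product: 18 6-(3-hydroxy-3-methylbutyl)-3-iodo-5,7-bis(methoxymethoxy)-4H-chromen-4-one, via enaminone 17 (not isolated)
Conditions: DMF-DMA, toluene, 95 °C; evaporate; then I2, pyridine, CHCl3, rt
Reagents that add atoms: N,N-dimethylformamide dimethyl acetal (COC(OC)N(C)C); iodine (II)
Why: Condensation of the methyl ketone with the formamide acetal gives the enaminone, and iodination of its α-carbon followed by addition–elimination of the only free ortho hydroxyl with loss of dimethylamine closes the pyranone (enaminone iodocyclisation to a 3-iodochromone), which places the chain at C6 because both oxygens flanking it are MOM-protected.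

Step 11
Reactants: 18 6-(3-hydroxy-3-methylbutyl)-3-iodo-5,7-bis(methoxymethoxy)-4H-chromen-4-one; 8 2,2-dimethyl-6-(4,4,5,5-tetramethyl-1,3,2-dioxaborolan-2-yl)-2H-chromen-5-ol
Product: 19 3-(5-hydroxy-2,2-dimethyl-2H-chromen-6-yl)-6-(3-hydroxy-3-methylbutyl)-5,7-bis(methoxymethoxy)-4H-chromen-4-one
Conditions: Pd(dppf)Cl2 (5 mol %), K2CO3, 1,4-dioxane/H2O, 80 °C
Reagents that add atoms: none
Why: Suzuki–Miyaura coupling of the 3-iodochromone (fast oxidative addition at the vinylogous acyl iodide) with the ortho-hydroxyarylboronate should form the C3–C1' bond of the isoflavone, the tertiary alcohol, MOM ethers and chromene being inert.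

Step 12
Reactants: 19 3-(5-hydroxy-2,2-dimethyl-2H-chromen-6-yl)-6-(3-hydroxy-3-methylbutyl)-5,7-bis(methoxymethoxy)-4H-chromen-4-one
Product: 20 Kanzonol T (5,7-dihydroxy-3-(5-hydroxy-2,2-dimethyl-2H-chromen-6-yl)-6-(3-hydroxy-3-methylbutyl)-4H-chromen-4-one)
Conditions: 3 M aq HCl, MeOH/THF, 40 °C
Reagents that add atoms: none
Why: Acid-catalysed acetal exchange with methanol should remove both MOM groups (the chelated 5-O-MOM first) under conditions too mild to ionise the tertiary alcohol or hydrate the chromene.

Compound list
1 | 2-bromo-5-fluorophenol | Oc1cc(F)ccc1Br | starting material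
2 | 3-bromo-6-fluoro-2-hydroxybenzaldehyde | O=Cc1c(F)ccc(Br)c1O | intermediate
3 | ethyl (E)-3-(3-bromo-6-fluoro-2-hydroxyphenyl)prop-2-enoate | CCOC(=O)/C=C/c1c(F)ccc(Br)c1O | intermediate
4 | 8-bromo-5-fluoro-2H-chromen-2-one | O=C1C=Cc2c(F)ccc(Br)c2O1 | intermediate
5 | dilithium 6-bromo-3-fluoro-2-[(Z)-3-methyl-3-oxidobut-1-enyl]phenolate | [Li]Oc1c(Br)ccc(F)c1/C=C\C(C)(C)O[Li] | intermediate
6 | 6-bromo-2,2-dimethyl-2H-chromen-5-ol | CC1(C)C=Cc2c(O)c(Br)ccc2O1 | intermediate
7 | lithium 6-lithio-2,2-dimethyl-2H-chromen-5-olate | [Li]Oc1c([Li])ccc2OC(C)(C)C=Cc12 | intermediate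
8 | 2,2-dimethyl-6-(4,4,5,5-tetramethyl-1,3,2-dioxaborolan-2-yl)-2H-chromen-5-ol | CC1(C)C=Cc2c(O)c(B3OC(C)(C)C(C)(C)O3)ccc2O1 | intermediate
9 | resorcinol (benzene-1,3-diol) | Oc1cccc(O)c1 | starting material
10 | 1,3-bis(methoxymethoxy)benzene | COCOc1cccc(OCOC)c1 | intermediate
11 | [2,6-bis(methoxymethoxy)phenyl]lithium | [Li]c1c(OCOC)cccc1OCOC | intermediate
12 | 4-[2,6-bis(methoxymethoxy)phenyl]-2-methylbutan-2-ol | CC(C)(O)CCc1c(OCOC)cccc1OCOC | intermediate
13 | 4-[2,6-bis(methoxymethoxy)-4-(4,4,5,5-tetramethyl-1,3,2-dioxaborolan-2-yl)phenyl]-2-methylbutan-2-ol | CC(C)(O)CCc1c(OCOC)cc(B2OC(C)(C)C(C)(C)O2)cc1OCOC | intermediate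
14 | 4-(3-hydroxy-3-methylbutyl)-3,5-bis(methoxymethoxy)phenol | CC(C)(O)CCc1c(OCOC)cc(O)cc1OCOC | intermediate
15 | 4-(3-hydroxy-3-methylbutyl)-3,5-bis(methoxymethoxy)phenyl acetate | CC(=O)Oc1cc(OCOC)c(CCC(C)(C)O)c(OCOC)c1 | intermediate
16 | 1-[2-hydroxy-5-(3-hydroxy-3-methylbutyl)-4,6-bis(methoxymethoxy)phenyl]ethan-1-one | CC(=O)c1c(O)cc(OCOC)c(CCC(C)(C)O)c1OCOC | intermediate
17 | (E)-3-(dimethylamino)-1-[2-hydroxy-5-(3-hydroxy-3-methylbutyl)-4,6-bis(methoxymethoxy)phenyl]prop-2-en-1-one | CN(C)/C=C/C(=O)c1c(O)cc(OCOC)c(CCC(C)(C)O)c1OCOC | intermediate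
18 | 6-(3-hydroxy-3-methylbutyl)-3-iodo-5,7-bis(methoxymethoxy)-4H-chromen-4-one | CC(C)(O)CCc1c(OCOC)cc2occ(I)c(=O)c2c1OCOC | intermediate
19 | 3-(5-hydroxy-2,2-dimethyl-2H-chromen-6-yl)-6-(3-hydroxy-3-methylbutyl)-5,7-bis(methoxymethoxy)-4H-chromen-4-one | CC(C)(O)CCc1c(OCOC)cc2occ(-c3ccc4c(c3O)C=CC(C)(C)O4)c(=O)c2c1OCOC | intermediate
20 | Kanzonol T | CC(C)(O)CCc1c(O)cc2occ(-c3ccc4c(c3O)C=CC(C)(C)O4)c(=O)c2c1O | target

Total step count: 12. Longest linear sequence: 8 steps (steps 5 to 12, from resorcinol); the ring B branch (steps 1 to 4) joins at step 11.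

Steps most likely to fail

Step 3. Fluoride displacement on the electron-rich phenoxide ring may lag behind, so that uncyclised Z-diol survives and then closes in the opposite sense through the phenol on work-up; conjugate addition of MeLi to the coumarin may also compete. The fallback gives up the lactone template and closes the same O–aryl bond on a neutral ring; it sets out from 2 and rejoins the route at 6. Aldehyde 2 would be protected (MOMCl, i-Pr2NEt, CH2Cl2) as 3-bromo-6-fluoro-2-(methoxymethoxy)benzaldehyde F1. A Z-selective Ando-type Horner–Wadsworth–Emmons olefination (ethyl (diphenoxyphosphoryl)acetate, NaH, THF, −78 °C) should give ethyl (Z)-3-[3-bromo-6-fluoro-2-(methoxymethoxy)phenyl]prop-2-enoate F2. MeLi would convert it into (Z)-4-[3-bromo-6-fluoro-2-(methoxymethoxy)phenyl]-2-methylbut-3-en-2-ol F3, which is isolable because the phenol is masked. KN(SiMe3)2 in DMF at 60 °C should then close the pyran ring to 6-bromo-5-(methoxymethoxy)-2,2-dimethyl-2H-chromene F4, and HCl in MeOH returns chromenol 6.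

Step 9. The photo-Fries rearrangement may stall through inner-filter absorption by the product and through escape of the radical pair, which returns phenol 14. The fallback builds the acetyl group by polar chemistry; it sets out from 14 and rejoins at 16. Phenol 14 would be ortho-formylated (MgCl2, Et3N, paraformaldehyde, MeCN) at either of its equivalent ortho carbons to 2-hydroxy-5-(3-hydroxy-3-methylbutyl)-4,6-bis(methoxymethoxy)benzaldehyde F5. Excess MeMgBr should give 1-[2-hydroxy-5-(3-hydroxy-3-methylbutyl)-4,6-bis(methoxymethoxy)phenyl]ethan-1-ol F6 (racemic; the stereocentre is removed again), and MnO2 in CH2Cl2 oxidises the benzylic alcohol to acetophenone 16.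

Step 6. The BF3-activated oxetane may ionise at its tertiary carbon (elimination or attack at the wrong carbon), and the Lewis acid may strip a MOM group before the hindered aryllithium attacks. The fallback builds the chain by cross-coupling and reduction; it sets out from 10 (through aryllithium 11) and rejoins at 12. Aryllithium 11 would be quenched with I2 to 2-iodo-1,3-bis(methoxymethoxy)benzene F7. Sonogashira coupling with 2-methylbut-3-yn-2-ol (Pd(PPh3)2Cl2, CuI, Et3N) should give 4-[2,6-bis(methoxymethoxy)phenyl]-2-methylbut-3-yn-2-ol F8, and hydrogenation (H2, Pd/C, EtOAc) gives alcohol 12.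

Further compounds
F1 | step 3 | 3-bromo-6-fluoro-2-(methoxymethoxy)benzaldehyde | COCOc1c(Br)ccc(F)c1C=O
F2 | step 3 | ethyl (Z)-3-[3-bromo-6-fluoro-2-(methoxymethoxy)phenyl]prop-2-enoate | CCOC(=O)/C=C\c1c(F)ccc(Br)c1OCOC
F3 | step 3 | (Z)-4-[3-bromo-6-fluoro-2-(methoxymethoxy)phenyl]-2-methylbut-3-en-2-ol | CC(C)(O)/C=C\c1c(F)ccc(Br)c1OCOC
F4 | step 3 | 6-bromo-5-(methoxymethoxy)-2,2-dimethyl-2H-chromene | COCOc1c(Br)ccc2OC(C)(C)C=Cc12
F5 | step 9 | 2-hydroxy-5-(3-hydroxy-3-methylbutyl)-4,6-bis(methoxymethoxy)benzaldehyde | O=Cc1c(O)cc(OCOC)c(CCC(C)(C)O)c1OCOC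
F6 | step 9 | 1-[2-hydroxy-5-(3-hydroxy-3-methylbutyl)-4,6-bis(methoxymethoxy)phenyl]ethan-1-ol (racemic) | CC(O)c1c(O)cc(OCOC)c(CCC(C)(C)O)c1OCOC
F7 | step 6 | 2-iodo-1,3-bis(methoxymethoxy)benzene | COCOc1cccc(OCOC)c1I
F8 | step 6 | 4-[2,6-bis(methoxymethoxy)phenyl]-2-methylbut-3-yn-2-ol | CC(C)(O)C#Cc1c(OCOC)cccc1OCOC
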